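**Assumption:** the target SMILES has no stereocentre and no stereogenic double bond, so the compound is achiral and no enantiocontrol is needed.

## Retrosynthetic overview

- Ring labels: ring A = methoxy-bearing 1,2,3-trisubstituted ring; ring B = meta-phenylene; ring C = phenol ring; ring D = para-phenylene.
- The target comes from a macrocyclic stilbene benzyl ether by one hydrogenation that saturates the D–A alkene and removes the benzyl group.
- The 18-membered ring is the only ring made; it is closed second to last by an intramolecular Wittig reaction (ring D benzylphosphonium onto ring A aldehyde).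
- The B–C ethano bridge comes from an intermolecular Perkin (aldol-type) condensation of an A–O–B arylacetic acid with a C–O–D aldehyde, then decarboxylation and diimide reduction.
- Each half is made by one SNAr diaryl ether synthesis from purchased benzene building blocks (nitrile on ring A and ester on ring D serve as latent aldehyde and latent benzyl bromide).

## Route

Step 1
Reactants: 1 3-hydroxyphenylacetic acid; 2 2-fluoro-3-methoxybenzonitrile
Product: 3 2-[3-(2-cyano-6-methoxyphenoxy)phenyl]acetic acid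
Conditions: K2CO3 (2.5 equiv), DMSO, 120 °C; acidic work-up
Reagents that add atoms: none
Why: SNAr (addition–elimination) in which the phenoxide of 1 displaces the fluoride activated by the ortho nitrile, the carboxylate being a spectator with no acidic α-CH.

Step 2
Reactants: 4 4-(benzyloxy)-3-hydroxybenzaldehyde; 5 methyl 4-fluorobenzoate
Product: 6 methyl 4-[2-(benzyloxy)-5-formylphenoxy]benzoate
Conditions: K2CO3, DMSO, 120–130 °C
Reagents that add atoms: none
Why: SNAr of the phenoxide on the para-ester-activated aryl fluoride; the non-enolisable aldehyde and the benzyl ether are inert to carbonate.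

Step 3
Reactants: 3 2-[3-(2-cyano-6-methoxyphenoxy)phenyl]acetic acid; 6 methyl 4-[2-(benzyloxy)-5-formylphenoxy]benzoate
Product: 8 (2E)-3-{4-(benzyloxy)-3-[4-(methoxycarbonyl)phenoxy]phenyl}-2-[3-(2-cyano-6-methoxyphenoxy)phenyl]prop-2-enoic acid, via acetic 2-[3-(2-cyano-6-methoxyphenoxy)phenyl]acetic anhydride 7 (not isolated)
Conditions: Ac2O, Et3N, 110 °C; then dilute aq. HCl
Reagents that add atoms: none
Why: Perkin condensation, in which the mixed anhydride is enolised by Et3N, adds in an intermolecular aldol reaction to the non-enolisable aldehyde and eliminates acetate to give the thermodynamically preferred (E)-acid with the two aryl groups cis; nitrile, ester and benzyl ether are inert.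

Step 4
Reactants: 8 the (E)-2,3-diarylacrylic acid
Product: 9 methyl 4-{2-(benzyloxy)-5-[(Z)-2-[3-(2-cyano-6-methoxyphenoxy)phenyl]ethenyl]phenoxy}benzoate
Conditions: Cu powder, quinoline, 210 °C
Reagents that add atoms: none
Why: copper-mediated protodecarboxylation of an α-arylcinnamic acid proceeds with retention to the (Z)-stilbene; any E isomer is harmless because the alkene is reduced next.

Step 5
Reactants: 9 the (Z)-stilbene
Product: 10 methyl 4-{2-(benzyloxy)-5-[2-[3-(2-cyano-6-methoxyphenoxy)phenyl]ethyl]phenoxy}benzoate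
Conditions: TsNHNH2 (excess), NaOAc, THF/H2O (1:1), reflux
Reagents that add atoms: none
Why: diimide reduction, in which diimide generated in situ transfers two hydrogens to the non-polar C=C only, so the benzyl ether, aryl nitrile and ester survive.

Step 6
Reactants: 10 the bibenzyl ester–nitrile
Product: 12 2-[3-[2-[4-(benzyloxy)-3-[4-(hydroxymethyl)phenoxy]phenyl]ethyl]phenoxy]-3-methoxybenzaldehyde, via ArCH2O–Al(i-Bu)2 / ArCH=N–Al(i-Bu)2 bis-aluminated adduct 11 (not isolated)
Conditions: i-Bu2AlH (4.5 equiv), CH2Cl2, −78 to 0 °C; then 1 M HCl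
Reagents that add atoms: water, O
Why: hydride reduction with i-Bu2AlH takes the ester to the primary alkoxide while the nitrile stops at the N-aluminated aldimine, which hydrolyses to the aldehyde on acidic work-up.

Step 7
Reactants: 12 the hydroxy aldehyde
Product: 13 2-[3-[2-[4-(benzyloxy)-3-[4-(bromomethyl)phenoxy]phenyl]ethyl]phenoxy]-3-methoxybenzaldehyde
Conditions: PBr3 (0.4 equiv), CH2Cl2, 0 °C
Reagents that add atoms: phosphorus tribromide, BrP(Br)Br
Why: the benzylic alcohol is activated as a phosphite ester and displaced by bromide (SN2); the aryl aldehyde and ethers do not react at 0 °C.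

Step 8
Reactants: 13 the bromo aldehyde
Product: 14 {4-[2-(benzyloxy)-5-[2-[3-(2-formyl-6-methoxyphenoxy)phenyl]ethyl]phenoxy]benzyl}triphenylphosphonium bromide
Conditions: PPh3, toluene, reflux
Reagents that add atoms: triphenylphosphine, c1ccc(cc1)P(c1ccccc1)c1ccccc1
Why: SN2 quaternisation of the reactive benzylic bromide gives the salt, which precipitates; the aldehyde is untouched in the absence of base.

Step 9
Reactants: 14 the phosphonium bromide aldehyde
Product: 16 macrocyclic stilbene benzyl ether (18-membered ring; ring D and ring A joined by CH=CH, ring C carrying OBn; Z isomer drawn, any E isomer converges in step 10), via benzylidene(triphenyl)phosphorane ylide 15 (not isolated)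
Conditions: NaOMe, CH2Cl2, rt, high dilution (slow addition, about 1 mM)
Reagents that add atoms: none
Why: intramolecular Wittig olefination of the semi-stabilised benzylic ylide onto the ring A aldehyde, with high dilution favouring ring closure over oligomerisation.

Step 10
Reactants: 16 the macrocyclic stilbene benzyl ether
Product: 17 target macrocycle (CNP0309263.0)
Conditions: H2 (1 atm), 10% Pd/C, EtOAc/EtOH, rt
Reagents that add atoms: none
Why: catalytic hydrogenation saturates the stilbene and hydrogenolyses the benzyl ether in one operation, while the aryl methyl ether and diaryl ethers are inert.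

## Compound list

1 | 3-hydroxyphenylacetic acid | OC(=O)Cc1cccc(O)c1 | starting material
2 | 2-fluoro-3-methoxybenzonitrile | COc1cccc(C#N)c1F | starting material
3 | 2-[3-(2-cyano-6-methoxyphenoxy)phenyl]acetic acid | COc1cccc(C#N)c1Oc1cccc(CC(=O)O)c1 | intermediate
4 | 4-(benzyloxy)-3-hydroxybenzaldehyde | O=Cc1ccc(OCc2ccccc2)c(O)c1 | starting material
5 | methyl 4-fluorobenzoate | COC(=O)c1ccc(F)cc1 | starting material
6 | methyl 4-[2-(benzyloxy)-5-formylphenoxy]benzoate | COC(=O)c1ccc(cc1)Oc1cc(C=O)ccc1OCc1ccccc1 | intermediate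
7 | acetic 2-[3-(2-cyano-6-methoxyphenoxy)phenyl]acetic anhydride | CC(=O)OC(=O)Cc1cccc(Oc2c(OC)cccc2C#N)c1 | intermediate (not isolated)
8 | (2E)-3-{4-(benzyloxy)-3-[4-(methoxycarbonyl)phenoxy]phenyl}-2-[3-(2-cyano-6-methoxyphenoxy)phenyl]prop-2-enoic acid | OC(=O)/C(c1cccc(Oc2c(OC)cccc2C#N)c1)=C/c1ccc(OCc2ccccc2)c(Oc2ccc(cc2)C(=O)OC)c1 | intermediate
9 | methyl 4-{2-(benzyloxy)-5-[(Z)-2-[3-(2-cyano-6-methoxyphenoxy)phenyl]ethenyl]phenoxy}benzoate | COC(=O)c1ccc(cc1)Oc1cc(\C=C/c2cccc(Oc3c(OC)cccc3C#N)c2)ccc1OCc1ccccc1 | intermediate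
10 | methyl 4-{2-(benzyloxy)-5-[2-[3-(2-cyano-6-methoxyphenoxy)phenyl]ethyl]phenoxy}benzoate | COC(=O)c1ccc(cc1)Oc1cc(CCc2cccc(Oc3c(OC)cccc3C#N)c2)ccc1OCc1ccccc1 | intermediate
11 | bis-aluminated adduct: ring D CH2O–Al(i-Bu)2 and ring A CH=N–Al(i-Bu)2 | CC(C)C[Al](CC(C)C)OCc1ccc(cc1)Oc1cc(CCc2cccc(Oc3c(OC)cccc3C=N[Al](CC(C)C)CC(C)C)c2)ccc1OCc1ccccc1 | intermediate (not isolated)
12 | 2-[3-[2-[4-(benzyloxy)-3-[4-(hydroxymethyl)phenoxy]phenyl]ethyl]phenoxy]-3-methoxybenzaldehyde | OCc1ccc(cc1)Oc1cc(CCc2cccc(Oc3c(OC)cccc3C=O)c2)ccc1OCc1ccccc1 | intermediate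
13 | 2-[3-[2-[4-(benzyloxy)-3-[4-(bromomethyl)phenoxy]phenyl]ethyl]phenoxy]-3-methoxybenzaldehyde | BrCc1ccc(cc1)Oc1cc(CCc2cccc(Oc3c(OC)cccc3C=O)c2)ccc1OCc1ccccc1 | intermediate
14 | {4-[2-(benzyloxy)-5-[2-[3-(2-formyl-6-methoxyphenoxy)phenyl]ethyl]phenoxy]benzyl}triphenylphosphonium bromide | [Br-].O=Cc1cccc(OC)c1Oc1cccc(CCc2ccc(OCc3ccccc3)c(Oc3ccc(C[P+](c4ccccc4)(c4ccccc4)c4ccccc4)cc3)c2)c1 | intermediate
15 | ylide of 14: ring D CH=PPh3, ring A CHO | O=Cc1cccc(OC)c1Oc1cccc(CCc2ccc(OCc3ccccc3)c(Oc3ccc(C=P(c4ccccc4)(c4ccccc4)c4ccccc4)cc3)c2)c1 | intermediate (not isolated)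
16 | macrocyclic stilbene benzyl ether: 18-membered ring, ring D–CH=CH–ring A (Z drawn), OBn on ring C, OMe on ring A | c1(/C=C\c2cccc(OC)c2Oc2cccc(CCc3ccc(OCc4ccccc4)c(c3)O5)c2)ccc5cc1 | intermediate
17 | target macrocycle: 18-membered bis(bibenzyl) bis(diaryl ether), OMe on ring A, OH on ring C | COc1cccc2c1Oc1cccc(c1)CCc1ccc(O)c(c1)Oc1ccc(cc1)CC2 | target

## Step count and risks

Total steps: 10. Longest linear sequence: 9 steps (1 → 3 → 8 → 9 → 10 → 12 → 13 → 14 → 16 → 17; the sequence from 4 through 6 is equally long).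

The three steps most likely to fail:

**Step 1 (SNAr on a nitrile-activated fluoride that is deactivated and hindered by the ortho methoxy group).** The fallback sets out from 1 and comes back at 3. Compound 1 is coupled under the same carbonate/DMSO regime at 90–100 °C with the much more electrophilic commercial 2-fluoro-3-methoxybenzaldehyde (COc1cccc(C=O)c1F) to give 2-[3-(2-formyl-6-methoxyphenoxy)phenyl]acetic acid F1. Heating F1 with NH2OH·HCl and HCO2Na in formic acid forms 2-[3-[2-[(E)-(hydroxyimino)methyl]-6-methoxyphenoxy]phenyl]acetic acid F2, which loses water in the same pot to deliver nitrile 3.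

**Step 4 (decarboxylation at 210 °C in the presence of a benzyl ether, an ester and a nitrile).** The fallback sets out from 8 and comes back at 10, bypassing 9 and step 5. The acrylic acid 8 is hydrogenated over Pd/C poisoned with Ph2S (H2, 1 atm, THF/MeOH), which spares the benzyl ether and nitrile, to give racemic 3-{4-(benzyloxy)-3-[4-(methoxycarbonyl)phenoxy]phenyl}-2-[3-(2-cyano-6-methoxyphenoxy)phenyl]propanoic acid F3. Coupling with 1-hydroxypyridine-2(1H)-thione (EDC·HCl, DMAP, CH2Cl2, dark) gives the Barton ester, 2-thioxopyridin-1(2H)-yl 3-{4-(benzyloxy)-3-[4-(methoxycarbonyl)phenoxy]phenyl}-2-[3-(2-cyano-6-methoxyphenoxy)phenyl]propanoate F4. Irradiation with a tungsten lamp in the presence of t-BuSH effects radical decarboxylation and hydrogen-atom transfer to give bibenzyl 10; the stereocentre of F3 is destroyed in this step.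

**Step 9 (macrocyclisation, at risk of oligomerisation).** The fallback sets out from 12 and comes back at 16. The benzylic alcohol of 12 is oxidised with MnO2 in CH2Cl2 to the dialdehyde 2-[3-[2-[4-(benzyloxy)-3-(4-formylphenoxy)phenyl]ethyl]phenoxy]-3-methoxybenzaldehyde F5. F5 is closed by an intramolecular McMurry coupling with low-valent titanium (TiCl4, Zn, pyridine, THF, reflux, syringe-pump addition at high dilution) to give the macrocyclic stilbene 16 as an E/Z mixture, which enters step 10 unchanged.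

## Further compounds

F1 | step 1 | 2-[3-(2-formyl-6-methoxyphenoxy)phenyl]acetic acid | COc1cccc(C=O)c1Oc1cccc(CC(=O)O)c1
F2 | step 1 | 2-[3-[2-[(E)-(hydroxyimino)methyl]-6-methoxyphenoxy]phenyl]acetic acid | COc1cccc(/C=N/O)c1Oc1cccc(CC(=O)O)c1
F3 | step 4 | 3-{4-(benzyloxy)-3-[4-(methoxycarbonyl)phenoxy]phenyl}-2-[3-(2-cyano-6-methoxyphenoxy)phenyl]propanoic acid (racemic) | OC(=O)C(Cc1ccc(OCc2ccccc2)c(Oc2ccc(cc2)C(=O)OC)c1)c1cccc(Oc2c(OC)cccc2C#N)c1
F4 | step 4 | 2-thioxopyridin-1(2H)-yl 3-{4-(benzyloxy)-3-[4-(methoxycarbonyl)phenoxy]phenyl}-2-[3-(2-cyano-6-methoxyphenoxy)phenyl]propanoate (racemic) | S=C1C=CC=CN1OC(=O)C(Cc1ccc(OCc2ccccc2)c(Oc2ccc(cc2)C(=O)OC)c1)c1cccc(Oc2c(OC)cccc2C#N)c1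
F5 | step 9 | 2-[3-[2-[4-(benzyloxy)-3-(4-formylphenoxy)phenyl]ethyl]phenoxy]-3-methoxybenzaldehyde | O=Cc1ccc(cc1)Oc1cc(CCc2cccc(Oc3c(OC)cccc3C=O)c2)ccc1OCc1ccccc1
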